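A small charge of substrate, 0.20 M, meets 2.00 equiv of reagent: together at the start in Wednesday's flask, with the substrate fed over 1.5 h in Tuesday's, with the reagent fed over 1.5 h in Thursday's.

| setting | spring | dusk | winter | midnight | Thursday's | Wednesday's | Tuesday's |
|---|---|---|---|---|---|---|---|
| substrate | 0.20 M | 0.20 M | 0.20 M | 0.10 M | 0.20 M | 0.20 M | 0.20 M (fed, over 1.5 h) |
| reagent | 2 equiv | 1.3 equiv | 3 equiv | 2 equiv | 2.00 equiv (fed, over 1.5 h) | 2.00 equiv | 2.00 equiv |
| remark | run made earlier | run made earlier | run made earlier | run made earlier | all else is in the flask from the start; the feed brings no volume worth counting | everything together at the start | all else is in the flask from the start; the feed brings no volume worth counting |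
| time |  |  |  |  | 2.0 h | 2.0 h | 2.0 h |

spring run (percent of the substrate charged)

| time / min | double product / % | mono adduct / % |
|---|---|---|
| 6.00 | 32.2 | 1.9 |
| 20.0 | 42.4 | 2.0 |
| 30.0 | 46.2 | 0 |
| 50.0 | 46.9 | 0 |
| 80.0 | 49.7 | 0 |

dusk run (percent of the substrate charged)

| time / h | double product / % | mono adduct / % |
|---|---|---|
| 0.200 | 32.5 | 3.1 |
| 0.333 | 36.4 | 0 |
| 0.667 | 40.2 | 1.7 |
| 1.33 | 42.4 | 0 |
| 2.50 | 45.9 | 0 |

winter run (percent of the substrate charged)

| time / h | double product / % | mono adduct / % |
|---|---|---|
| 0.200 | 43.9 | 0.2 |
| 0.667 | 52.4 | 0.3 |
| 1.00 | 55.7 | 0 |
| 1.50 | 60.1 | 2.1 |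
| 2.50 | 65.6 | 0 |

midnight run (percent of the substrate charged)

| time / h | double product / % | mono adduct / % |
|---|---|---|
| 0.200 | 33.0 | 3.5 |
| 0.667 | 43.4 | 2.0 |
| 1.00 | 44.7 | 0.4 |
| 1.50 | 48.5 | 1.0 |
| 2.50 | 54.5 | 0 |

(each reading ± 1 percentage point)



* which flask leads in amount of double product, in percent of the substrate charged ("all alike" within 1.5 percentage points) (Thursday's / Wednesday's / Tuesday's / all alike)
* how much double product is there at the end, in percent of the substrate charged: Thursday's
* how much double product is there at the end, in percent of the substrate charged: Wednesday's
* how much double product is there at the end, in percent of the substrate charged: Tuesday's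

The spring run, which is Wednesday's recipe, looks contradictory. Double product reaches 32.2% within 6.00 min, yet gains 7.3 percentage points between 20.0 min and 80.0 min. If each double product holds two reagent, about half of the reagent still stands at the last reading.

The fraction left, one minus the double product, clears this up better than the fraction made. It falls at first at 3.89 h⁻¹. Between the same later readings it falls at 0.136 h⁻¹, the creep constant: the logarithm of the ratio of the fractions left, per hour, once the burst is over. The first rate is far faster than the later one, so what is left after the burst does not behave like what was charged. The constant is a reading, and each reading in it carries 1 point.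

My own reckoning takes the 50.3% left at 80.0 min through the last 40.0 min at that constant, which gives 54.0% for Wednesday's.

The forecast gave Wednesday's 53%, Tuesday's 72% and Thursday's 33%, so it named Tuesday's as leader, holding that “slow substrate feed into excess reagent keeps substrate low, suppressing diversion”.

The flasks give 54.1% for Wednesday's, 46.4% for Tuesday's and 44.1% for Thursday's, so Wednesday's leads.

    substrate + reagent ⇌ mono adduct + released group (K = 0.620, k = 0.0130 M⁻¹ s⁻¹)
    substrate + reagent → other mono adduct + released group (k = 4.20 × 10⁻⁴ M⁻¹ s⁻¹)
    reagent + mono adduct → double product + released group (k = 0.0300 M⁻¹ s⁻¹)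
    reagent + other mono adduct → double product + released group (k = 0.0270 M⁻¹ s⁻¹)
    substrate + released group ⇌ idle adduct, settled at all times (K = 460 M⁻¹)
    substrate ⇌ dormant form (K = 2.20, k = 7.70 × 10⁻⁴ s⁻¹)

Without the reaction of reagent + mono adduct to double product, the gap between Wednesday's and Thursday's narrows from 10 points to 2 points, so this step is a part of the reason, and the narrowing is greater than without substrate to dormant form, both ways, which leaves 5.5 points. Thursday's 55.9% left, taken on at the creep constant, gives 51.2% double product at 3.00 h, and Thursday's flask read then holds 51.3%.

The earlier runs and the new flask were generated by integration from invented constants; scatter was added.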